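## Retrosynthetic overview

- **Feature:** in ring B (C5–C10) the methyl on quaternary C10 and the isopropenyl carbon C11 on C7 lie on the same (β) face. Annulating plain dihydrocarvone gives the opposite relation. C11 is therefore tied to C6 as a C6–C7–C11 cyclopropane that blocks the β face while C10 becomes quaternary, and this bond is cut afterwards.
- **Key disconnection:** ring A (C1–C5, C10) is taken apart at C1–C10 (Michael) and C4=C5 (aldol condensation). This leads to 2-carone and (E)-6,6-dimethoxyhex-4-en-3-one, whose acetal carbon is C7′.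
- **After the annulation:** HCl opens C6–C11 and loss of HCl gives the isopropenyl group. Li/NH3 sets 5α-H. The C3 enol triflate leads to the Δ3-alkene, then the 3α,4α-epoxide, then the 4α-ol.
- **C7′–C1′ bond:** the 1β-carbaldehyde is joined to lithiated tris-MOM-phloroglucinol, followed by radical deoxygenation. Isobutyryl and formyl groups come from two directed lithiations, and mild acid deprotection is last.
- **Ring order:** ring B (from carvone), temporary cyclopropane, ring A, cyclopropane removed. The arene is bought.

Key step: step 6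

**Remark on numbering.** Eudesmane numbering is used: C14 is Me on C10, C15 is Me on C4, C7′ is the extra carbon on C1, and β is the face of Me-10. Centres that are erased later are carried as mixtures: C10 in 2–4, the carbinol of 6, C4/C5 of 10, C7′ in 19 and 24–26, and the isobutyl carbinol in 30–32.

**Remark on C1.** A 1β (equatorial) formyl group is gauche to both Me-10 and C9. It is favoured over the 1α epimer by only about one gauche interaction. C1 is therefore fixed kinetically in step 6, later steps avoid enolising conditions at C1, and base equilibration is not relied on.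

## Route

Step 1
Reactants: 1 (R)-(−)-carvone
Product: 2 (2R,5R)-dihydrocarvone
Conditions: Zn dust, KOH, EtOH–H2O, reflux
Reagents that add atoms: none
Why: Dissolving-metal conjugate reduction saturates only the electron-poor enone C=C, leaves the isolated isopropenyl group and the C7 centre alone, and gives C10 as an epimer mixture (trans major) that does not matter because C10 is enolised in step 6.

Step 2
Reactants: 2 (2R,5R)-dihydrocarvone
Product: 3 (2R,5R)-5-(2-bromopropan-2-yl)-2-methylcyclohexanone
Conditions: HBr (33 % in AcOH), 0 °C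
Reagents that add atoms: hydrogen bromide, Br
Why: Markovnikov hydrobromination of the 1,1-disubstituted alkene places bromine on tertiary C11 and creates no stereocentre.

Step 3
Reactants: 3 (2R,5R)-5-(2-bromopropan-2-yl)-2-methylcyclohexanone
Product: 4 2-carone, (1S,3R,6R)-3,7,7-trimethylbicyclo[4.1.0]heptan-2-one
Conditions: KOH, MeOH, 0 °C → rt
Reagents that add atoms: none
Why: Intramolecular enolate alkylation (3-exo-tet, the classical carone ring closure): only the C6 enolate can reach C11, and because a cyclopropane can be fused to the six-membered ring only in cis fashion, the new C6 centre is dictated by C7.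

Step 4
Reactants: 5 (E)-4,4-dimethoxybut-2-enal
Product: 6 (E)-6,6-dimethoxyhex-4-en-3-ol (racemic)
Conditions: EtMgBr, THF, −78 → 0 °C; aq. NH4Cl
Reagents that add atoms: ethylmagnesium bromide, CC[Mg]Br
Why: Grignard 1,2-addition to the unhindered enal carbonyl is faster than conjugate addition, the acetal is inert to the reagent, and the racemic carbinol centre is erased in step 5.

Step 5
Reactants: 6 (E)-6,6-dimethoxyhex-4-en-3-ol
Product: 7 (E)-6,6-dimethoxyhex-4-en-3-one
Conditions: activated MnO2, CH2Cl2, rt
Reagents that add atoms: none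
Why: Neutral MnO2 oxidation of an allylic alcohol keeps the acid-labile acetal and the E-alkene intact.

Step 6
Reactants: 4 2-carone; 7 (E)-6,6-dimethoxyhex-4-en-3-one
Product: 11 1β-(dimethoxymethyl)-6,11-cycloeudesm-4-en-3-one (10β-Me; cyclopropane C6–C7–C11 on the β face), via carone lithium enolate 8 (not isolated), via Michael diketone 9 (not isolated), via ketol 10 (not isolated)
Conditions: LDA, THF, −78 → 0 °C; 7, −78 → 0 °C; then NaOMe, MeOH, 0 → 50 °C
Reagents that add atoms: none
Why: LDA removes H-10, the only α-proton of 4 whose loss does not place a double bond exocyclic to the cyclopropane, so enolate 8 forms regiospecifically and adds through C10 to the β-carbon C1 of 7 (any 1,2-aldolate reverts on warming) to give diketone 9, after which methoxide lets C4 of the ethyl ketone attack the C5 carbonyl and ketol 10 loses hydroxide by E1cB to give the tetrasubstituted C4=C5 enone. The closest known reactions are the Robinson annulations of 2-carone with methyl or ethyl vinyl ketone and of 2-methylcyclohexanone enolates with (E)-pent-3-en-2-one, and the present case joins the two. Ring A is the only ring closed, by a 6-(enolendo)-exo-trig aldol addition, and nothing competes because C5 has no second enolisable neighbour and attack from C2 would make a cyclobutane. C10 is controlled by the cyclopropane: the endo methyl on C11 covers the β face of 8, the acceptor bonds on the α face, and Me-10 is left β, cis to C11. C1 is controlled by a lithium-bridged closed transition state in which the acceptor carbonyl lies over the enolate oxygen (on the Me-10 side of C5=C10), so the acetal group points away from ring B rather than over it, which gives the 1β product with the acetal cis to Me-10, the sense known from the cis-vicinal dimethyl octalones made with pentenone. The step needs 1,4- over 1,2-addition and C–C bond formation faster than proton transfer to 8; the inductive pull of the acetal raises the electrophilicity of C1, no leaving group sits β to any enolate carbon, and the irreversible dehydration drains the equilibria towards 11.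

Step 7
Reactants: 11 1β-(dimethoxymethyl)-6,11-cycloeudesm-4-en-3-one
Product: 12 11-chloro-1β-(dimethoxymethyl)eudesm-4-en-3-one
Conditions: dry HCl, MeOH, 0 °C
Reagents that add atoms: hydrogen chloride, Cl
Why: Acid-induced homoconjugate opening of an enone-conjugated cyclopropane: O-protonation makes C6–C11, the strained bond that overlaps with the enone π system and ends at a tertiary carbon, break under chloride attack at C11 to a dienol that tautomerises to the Δ4-3-one, C7 is not touched, and methanol as solvent holds C7′ at the dimethyl acetal stage.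

Step 8
Reactants: 12 11-chloro-1β-(dimethoxymethyl)eudesm-4-en-3-one
Product: 13 1β-(dimethoxymethyl)eudesma-4,11-dien-3-one (7β-isopropenyl, 10β-Me)
Conditions: AgOTf, 2,6-di-tert-butyl-4-methylpyridine, CH2Cl2, −20 °C → rt
Reagents that add atoms: none
Why: Silver-assisted E1 dehydrochlorination: chloride abstraction gives the C11 cation, which should lose one of six exposed methyl protons rather than the single hindered H-7 lying near the nodal plane of the empty orbital, while the hindered pyridine scavenges triflic acid so that neither acetal nor new alkene sees acid and no dienolate forms that could re-close the cyclopropane; any Δ7(11) isomer is to be removed on AgNO3-impregnated silica.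

Step 9
Reactants: 13 1β-(dimethoxymethyl)eudesma-4,11-dien-3-one
Product: 15 1β-(dimethoxymethyl)-5αH-eudesma-3,11-dien-3-yl triflate, via lithium enolate 14 (not isolated)
Conditions: Li, NH3(l), THF, t-BuOH (1 equiv), −78 → −33 °C; isoprene; NH3 evaporated; PhNTf2, THF, 0 °C → rt
Reagents that add atoms: N-phenylbis(trifluoromethanesulfonimide), O=S(=O)(N(c1ccccc1)S(=O)(=O)C(F)(F)F)C(F)(F)F
Why: Dissolving-metal enone reduction with regiospecific enolate trapping: the β-carbanion at C5 is protonated axially from the α face to give the trans-decalin (5α-H), the resulting C3–C4 enolate 14 is O-triflated before it can equilibrate, and the isolated alkene and the acetal are inert to Li/NH3.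

Step 10
Reactants: 15 1β-(dimethoxymethyl)-5αH-eudesma-3,11-dien-3-yl triflate
Product: 16 1β-(dimethoxymethyl)-5αH-eudesma-3,11-diene
Conditions: Pd(OAc)2 (cat.), PPh3, HCO2H, n-Bu3N, DMF, 60 °C
Reagents that add atoms: none
Why: Palladium-catalysed formate hydrogenolysis of a vinyl triflate (oxidative addition, formate decarboxylation, reductive elimination) replaces OTf by H without moving the double bond, and the excess amine keeps the medium non-acidic for the acetal.

Step 11
Reactants: 16 1β-(dimethoxymethyl)-5αH-eudesma-3,11-diene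
Product: 17 3α,4α-epoxy-1β-(dimethoxymethyl)-5αH-eudesm-11-ene
Conditions: mCPBA (1 equiv), NaHCO3, CH2Cl2, −20 → 0 °C
Reagents that add atoms: 3-chloroperoxybenzoic acid, O=C(OO)c1cccc(Cl)c1
Why: Prilezhaev epoxidation: the trisubstituted Δ3 alkene is more nucleophilic than the 1,1-disubstituted isopropenyl group, so one equivalent of peracid at low temperature should react there first, and the axial 10β-methyl blocks the β face so that oxygen arrives from the α face and fixes the C4–O configuration.

Step 12
Reactants: 17 3α,4α-epoxy-1β-(dimethoxymethyl)-5αH-eudesm-11-ene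
Product: 18 1β-(dimethoxymethyl)-5αH-eudesm-11-en-4α-ol
Conditions: LiEt3BH, THF, 0 → 65 °C
Reagents that add atoms: none
Why: SN2 epoxide opening by the strongly nucleophilic, bulky triethylborohydride should take place at secondary C3 rather than at tertiary C4 (which is also screened by the syn-axial Me-10), the C4–O bond is never broken, and the product therefore keeps 4α-OH and 4β-Me.

Step 13
Reactants: 18 1β-(dimethoxymethyl)-5αH-eudesm-11-en-4α-ol
Product: 20 4α-(triethylsilyloxy)-5αH-eudesm-11-ene-1β-carbaldehyde, via lutidinium salt 19 (not isolated)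
Conditions: TESOTf (excess), 2,6-lutidine, CH2Cl2, 0 °C; then H2O
Reagents that add atoms: triethylsilyl triflate, CC[Si](CC)(CC)OS(=O)(=O)C(F)(F)F; water, O
Why: Silyl-triflate/pyridine-base acetal cleavage: TESOTf ionises the acetal, lutidine captures the oxocarbenium ion as salt 19 and water hydrolyses it under weakly basic conditions, while the same reagent silylates the tertiary alcohol, so the alkene, the C4 centre and the epimerisable C1 centre never meet aqueous acid.

Step 14
Reactants: 21 phloroglucinol
Product: 22 1,3,5-tris(methoxymethoxy)benzene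
Conditions: MOMCl, i-Pr2NEt, CH2Cl2, 0 °C → rt
Reagents that add atoms: chloromethyl methyl ether, COCCl
Why: O-Alkylation of the phenol with a hard oxocarbenium-type electrophile and an amine base gives the tris-ether, whose OMOM groups later direct lithiation and leave under mild acid.

Step 15
Reactants: 20 4α-(triethylsilyloxy)-5αH-eudesm-11-ene-1β-carbaldehyde; 22 1,3,5-tris(methoxymethoxy)benzene
Product: 24 C7′-carbinol, 1β-[hydroxy(2,4,6-tris(methoxymethoxy)phenyl)methyl]-4α-(triethylsilyloxy)-5αH-eudesm-11-ene (C7′ epimers), via aryllithium 23 (not isolated)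
Conditions: 22, n-BuLi, THF, 0 °C; then 20, −78 → −20 °C
Reagents that add atoms: none
Why: Directed ortho-metalation at a position flanked by two OMOM groups, followed by 1,2-addition to the aldehyde at low temperature, where addition should outrun enolisation at C1; both C7′ epimers are used because this centre is removed in step 17.

Step 16
Reactants: 24 C7′-carbinol
Product: 26 C7′ O-alkyl S-methyl xanthate of 24, via sodium xanthate 25 (not isolated)
Conditions: NaH, THF, 0 °C; CS2, 0 °C → rt; then MeI
Reagents that add atoms: carbon disulfide, S=C=S; iodomethane, CI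
Why: Xanthate formation (first half of the Barton–McCombie sequence): the small electrophile CS2 reaches the hindered alkoxide, and the TES ether leaves no second hydroxyl to compete.

Step 17
Reactants: 26 C7′ xanthate
Product: 27 1β-[2,4,6-tris(methoxymethoxy)benzyl]-4α-(triethylsilyloxy)-5αH-eudesm-11-ene
Conditions: n-Bu3SnH, Et3B (cat.), air, toluene, rt
Reagents that add atoms: none
Why: Barton–McCombie deoxygenation run at room temperature with Et3B/air initiation, so that the ionisation-prone benzylic xanthate does not rearrange or eliminate thermally; the benzylic radical has no alkene within reach of a favourable cyclisation and only abstracts hydrogen, so C1 is not disturbed.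

Step 18
Reactants: 27 1β-[2,4,6-tris(methoxymethoxy)benzyl]-4α-(triethylsilyloxy)-5αH-eudesm-11-ene; 28 isobutyraldehyde
Product: 30 3′-(1-hydroxy-2-methylpropyl) derivative of 27 (carbinol epimers), via aryllithium 29 (not isolated)
Conditions: n-BuLi, THF, −20 → 0 °C; then 28, −78 → 0 °C
Reagents that add atoms: none
Why: Directed ortho-metalation of one of the two equivalent ring positions between OMOM groups (no TMEDA, so the allylic isopropenyl methyl is not metalated) and addition to the aldehyde; the carbinol epimers converge in step 20.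

Step 19
Reactants: 30 3′-(1-hydroxy-2-methylpropyl) derivative of 27
Product: 32 5′-formyl-3′-(1-hydroxy-2-methylpropyl) derivative of 27, via dilithio species 31 (not isolated)
Conditions: n-BuLi (2.5 equiv), THF, 0 °C; then DMF, −78 °C → rt; aq. NH4Cl
Reagents that add atoms: N,N-dimethylformamide, CN(C)C=O
Why: After deprotonation of the hydroxyl, the last ring C–H, again flanked by two OMOM groups, is lithiated and formylated with DMF (Bouveault-type formylation), and the tetrahedral adduct releases the aldehyde only on work-up.

Step 20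
Reactants: 32 5′-formyl-3′-(1-hydroxy-2-methylpropyl) derivative of 27
Product: 33 fully protected target (3′-isobutyryl, 5′-formyl, three OMOM, 4α-OTES)
Conditions: Dess–Martin periodinane, NaHCO3, CH2Cl2, rt
Reagents that add atoms: none
Why: Dess–Martin oxidation converts the only secondary alcohol into the aryl ketone under near-neutral conditions that spare the aldehyde, alkene, MOM and TES groups.

Step 21
Reactants: 33 fully protected target
Product: 34 CNP0498016.1 (target)
Conditions: p-TsOH·H2O, MeOH, rt → 40 °C
Reagents that add atoms: none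
Why: Acid-catalysed acetal exchange and silyl ether methanolysis: each MOM ether is ortho to a carbonyl group and is cleaved under mild acid, the TES ether falls at the same time, and the unactivated tertiary alcohol and the 1,1-disubstituted alkene should not be ionised or protonated at this acidity.

## Compound list

1 | (R)-(−)-carvone | CC1=CC[C@H](CC1=O)C(C)=C | starting material
2 | (2R,5R)-dihydrocarvone | C[C@@H]1CC[C@H](CC1=O)C(C)=C | intermediate
3 | (2R,5R)-5-(2-bromopropan-2-yl)-2-methylcyclohexanone | C[C@@H]1CC[C@H](CC1=O)C(C)(C)Br | intermediate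
4 | 2-carone, (1S,3R,6R)-3,7,7-trimethylbicyclo[4.1.0]heptan-2-one | C[C@@H]1CC[C@@H]2[C@H](C1=O)C2(C)C | intermediate
5 | (E)-4,4-dimethoxybut-2-enal | COC(OC)/C=C/C=O | starting material
6 | (E)-6,6-dimethoxyhex-4-en-3-ol | CCC(O)/C=C/C(OC)OC | intermediate
7 | (E)-6,6-dimethoxyhex-4-en-3-one | CCC(=O)/C=C/C(OC)OC | intermediate
8 | lithium C5=C10 enolate of 2-carone | CC1=C([O-])[C@H]2[C@@H](CC1)C2(C)C.[Li+] | intermediate
9 | Michael diketone, 3-(1,1-dimethoxy-4-oxohexan-2-yl)-3,7,7-trimethylbicyclo[4.1.0]heptan-2-one (C10 and C1 as in 11) | CCC(=O)C[C@@H](C(OC)OC)[C@]1(C)CC[C@@H]2[C@H](C1=O)C2(C)C | intermediate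
10 | ketol, 5-hydroxy-1β-(dimethoxymethyl)-6,11-cycloeudesman-3-one | CC1C(=O)C[C@@H](C(OC)OC)[C@]2(C)CC[C@H]3C(C)(C)[C@H]3C12O | intermediate
11 | 1β-(dimethoxymethyl)-6,11-cycloeudesm-4-en-3-one | CC1=C2[C@H]3[C@@H](CC[C@@]2(C)[C@H](C(OC)OC)CC1=O)C3(C)C | intermediate
12 | 11-chloro-1β-(dimethoxymethyl)eudesm-4-en-3-one | CC(C)(Cl)[C@@H]1CC[C@@]2(C)[C@H](C(OC)OC)CC(=O)C(C)=C2C1 | intermediate
13 | 1β-(dimethoxymethyl)eudesma-4,11-dien-3-one | C=C(C)[C@@H]1CC[C@@]2(C)[C@H](C(OC)OC)CC(=O)C(C)=C2C1 | intermediate
14 | lithium C3=C4 enolate (5α-H) | C=C(C)[C@@H]1CC[C@@]2(C)[C@H](C(OC)OC)CC([O-])=C(C)[C@@H]2C1.[Li+] | intermediate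
15 | 1β-(dimethoxymethyl)-5αH-eudesma-3,11-dien-3-yl triflate | C=C(C)[C@@H]1CC[C@@]2(C)[C@H](C(OC)OC)CC(OS(=O)(=O)C(F)(F)F)=C(C)[C@@H]2C1 | intermediate
16 | 1β-(dimethoxymethyl)-5αH-eudesma-3,11-diene | C=C(C)[C@@H]1CC[C@@]2(C)[C@H](C(OC)OC)CC=C(C)[C@@H]2C1 | intermediate
17 | 3α,4α-epoxy-1β-(dimethoxymethyl)-5αH-eudesm-11-ene | C=C(C)[C@@H]1CC[C@@]2(C)[C@H](C(OC)OC)C[C@H]3O[C@@]3(C)[C@@H]2C1 | intermediate
18 | 1β-(dimethoxymethyl)-5αH-eudesm-11-en-4α-ol | C=C(C)[C@@H]1CC[C@@]2(C)[C@H](C(OC)OC)CC[C@@](C)(O)[C@@H]2C1 | intermediate
19 | N-(C7′-methoxyalkyl)-2,6-lutidinium triflate, 4α-OTES | C=C(C)[C@@H]1CC[C@@]2(C)[C@H](C(OC)[n+]3c(C)cccc3C)CC[C@@](C)(O[Si](CC)(CC)CC)[C@@H]2C1.[O-]S(=O)(=O)C(F)(F)F | intermediate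
20 | 4α-(triethylsilyloxy)-5αH-eudesm-11-ene-1β-carbaldehyde | C=C(C)[C@@H]1CC[C@@]2(C)[C@H](C=O)CC[C@@](C)(O[Si](CC)(CC)CC)[C@@H]2C1 | intermediate
21 | phloroglucinol | Oc1cc(O)cc(O)c1 | starting material
22 | 1,3,5-tris(methoxymethoxy)benzene | COCOc1cc(OCOC)cc(OCOC)c1 | intermediate
23 | 2,4,6-tris(methoxymethoxy)phenyllithium | [Li]c1c(OCOC)cc(OCOC)cc1OCOC | intermediate
24 | C7′-carbinol | C=C(C)[C@@H]1CC[C@@]2(C)[C@H](C(O)c3c(OCOC)cc(OCOC)cc3OCOC)CC[C@@](C)(O[Si](CC)(CC)CC)[C@@H]2C1 | intermediate
25 | sodium C7′-xanthate | C=C(C)[C@@H]1CC[C@@]2(C)[C@H](C(OC(=S)[S-])c3c(OCOC)cc(OCOC)cc3OCOC)CC[C@@](C)(O[Si](CC)(CC)CC)[C@@H]2C1.[Na+] | intermediate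
26 | C7′ S-methyl xanthate | C=C(C)[C@@H]1CC[C@@]2(C)[C@H](C(OC(=S)SC)c3c(OCOC)cc(OCOC)cc3OCOC)CC[C@@](C)(O[Si](CC)(CC)CC)[C@@H]2C1 | intermediate
27 | 1β-[2,4,6-tris(methoxymethoxy)benzyl]-4α-(triethylsilyloxy)-5αH-eudesm-11-ene | C=C(C)[C@@H]1CC[C@@]2(C)[C@H](Cc3c(OCOC)cc(OCOC)cc3OCOC)CC[C@@](C)(O[Si](CC)(CC)CC)[C@@H]2C1 | intermediate
28 | isobutyraldehyde | CC(C)C=O | starting material
29 | 3′-lithio derivative of 27 | C=C(C)[C@@H]1CC[C@@]2(C)[C@H](Cc3c(OCOC)cc(OCOC)c([Li])c3OCOC)CC[C@@](C)(O[Si](CC)(CC)CC)[C@@H]2C1 | intermediate
30 | 3′-(1-hydroxy-2-methylpropyl) derivative of 27 | C=C(C)[C@@H]1CC[C@@]2(C)[C@H](Cc3c(OCOC)cc(OCOC)c(C(O)C(C)C)c3OCOC)CC[C@@](C)(O[Si](CC)(CC)CC)[C@@H]2C1 | intermediate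
31 | 5′-lithio lithium alkoxide of 30 | C=C(C)[C@@H]1CC[C@@]2(C)[C@H](Cc3c(OCOC)c([Li])c(OCOC)c(C(O[Li])C(C)C)c3OCOC)CC[C@@](C)(O[Si](CC)(CC)CC)[C@@H]2C1 | intermediate
32 | 5′-formyl-3′-(1-hydroxy-2-methylpropyl) derivative of 27 | C=C(C)[C@@H]1CC[C@@]2(C)[C@H](Cc3c(OCOC)c(C=O)c(OCOC)c(C(O)C(C)C)c3OCOC)CC[C@@](C)(O[Si](CC)(CC)CC)[C@@H]2C1 | intermediate
33 | fully protected target | C=C(C)[C@@H]1CC[C@@]2(C)[C@H](Cc3c(OCOC)c(C=O)c(OCOC)c(C(=O)C(C)C)c3OCOC)CC[C@@](C)(O[Si](CC)(CC)CC)[C@@H]2C1 | intermediate
34 | CNP0498016.1 | C=C(C)[C@@H]1CC[C@@]2(C)[C@H](Cc3c(O)c(C=O)c(O)c(C(=O)C(C)C)c3O)CC[C@@](C)(O)[C@@H]2C1 | target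

## Step count and risks

Total step count: 21.
Longest linear sequence: 18 (steps 1–3, 6–13, 15–21).

**Step 6.**
- What may go wrong: the hindered tetrasubstituted enolate may add too slowly to the β-substituted acceptor. Proton transfer from the acceptor (α′ or acetal γ-position) and retro-Michael cleavage would then take over. Alternatively, the closed transition state may be loosened, so that the topicity at C1 erodes.
- Fallback: it sets out from 4 (as enolate 8) and comes back at 11.
- Lithiated 3,3-dimethoxyprop-1-yne is acylated with N-methoxy-N-methylpropanamide to give 6,6-dimethoxyhex-4-yn-3-one F1.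
- Enolate 8 adds to the unhindered sp carbon of this ynone, again from the α face. NaOMe/MeOH then closes ring A to the cross-conjugated 1-(dimethoxymethyl)-6,11-cycloeudesma-1,4-dien-3-one F2.
- Copper hydride conjugate reduction (Stryker's reagent, benzene, rt) of the less substituted Δ1 bond delivers hydride to C1 from the α face, anti to Me-10. This sets 1β independently of Michael topicity and gives 11.

**Step 12.**
- What may go wrong: opening at C3 is the diequatorial (anti-Fürst–Plattner) mode of this rigid epoxide and may be slow. Hydride attack at C4 or base-induced isomerisation to an allylic alcohol may then compete.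
- Fallback: it sets out from 13 and comes back at 18, and it also bypasses steps 9–11.
- Li/NH3 reduction is followed by TMSCl/Et3N trapping to give the 3-(trimethylsilyloxy)-Δ3 enol ether F3.
- Rubottom oxidation (mCPBA, NaHCO3, then buffered Bu4NF) attacks the electron-rich enol ether from the α face in preference to the isopropenyl group. It gives 4α-hydroxy-1β-(dimethoxymethyl)-5αH-eudesm-11-en-3-one F4.
- TsNHNH2 in MeOH gives the tosylhydrazone F5. Catecholborane followed by NaOAc·3H2O in warm CHCl3 reduces C3 to CH2 and gives 18.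

**Step 8.**
- What may go wrong: regiocontrol may be lost in the proton loss from the C11 cation, through competing loss of H-7 or a hydride shift from C7. This would give alkene isomers that are hard to separate.
- Fallback: it sets out from 12 and comes back at 13.
- Silver-assisted hydrolysis (AgNO3, CaCO3, aqueous acetone) gives 11-hydroxy-1β-(dimethoxymethyl)eudesm-4-en-3-one F6.
- The Burgess reagent (benzene, 50 °C) removes water by a syn (Ei) elimination. This pathway draws on the six methyl hydrogens rather than the single H-7 and involves neither acid nor enolate.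

## Further compounds

F1 | step 6 | 6,6-dimethoxyhex-4-yn-3-one | CCC(=O)C#CC(OC)OC
F2 | step 6 | 1-(dimethoxymethyl)-6,11-cycloeudesma-1,4-dien-3-one | CC1=C2[C@H]3[C@@H](CC[C@@]2(C)C(C(OC)OC)=CC1=O)C3(C)C
F3 | step 12 | 1β-(dimethoxymethyl)-3-(trimethylsilyloxy)-5αH-eudesma-3,11-diene | C=C(C)[C@@H]1CC[C@@]2(C)[C@H](C(OC)OC)CC(O[Si](C)(C)C)=C(C)[C@@H]2C1
F4 | step 12 | 4α-hydroxy-1β-(dimethoxymethyl)-5αH-eudesm-11-en-3-one | C=C(C)[C@@H]1CC[C@@]2(C)[C@H](C(OC)OC)CC(=O)[C@@](C)(O)[C@@H]2C1
F5 | step 12 | tosylhydrazone of F4 | C=C(C)[C@@H]1CC[C@@]2(C)[C@H](C(OC)OC)CC(=NNS(=O)(=O)c3ccc(C)cc3)[C@@](C)(O)[C@@H]2C1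
F6 | step 8 | 11-hydroxy-1β-(dimethoxymethyl)eudesm-4-en-3-one | CC(C)(O)[C@@H]1CC[C@@]2(C)[C@H](C(OC)OC)CC(=O)C(C)=C2C1
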